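Seconds are the unit of the quantity I follow here: the time in which [target] would reach the charge of starting material if its square grew steadily, as it does once the catalyst waits on its own product.

    starting material + free catalyst ⇌ catalyst intermediate A (K1 = 15 M⁻¹, k1 = 1200 M⁻¹ s⁻¹, Ea1 = 37.0 kJ mol⁻¹, ΔH1 = −38.0 kJ mol⁻¹)
    reagent + catalyst intermediate A → catalyst intermediate B (k2 = 1400 M⁻¹ s⁻¹, Ea2 = 37.0 kJ mol⁻¹)
    catalyst intermediate B → released group + catalyst intermediate C (k3 = 190 s⁻¹, Ea3 = 58.0 kJ mol⁻¹)
    catalyst intermediate C ⇌ free catalyst + target (K4 = 0.24 M, k4 = 200 s⁻¹, Ea4 = 41.0 kJ mol⁻¹, ΔH4 = −88.0 kJ mol⁻¹)
    free catalyst + impurity → spent catalyst (k5 = 6.4 × 10⁵ M⁻¹ s⁻¹, Ea5 = 10.0 kJ mol⁻¹)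
    (constants at −20 °C)

| flask | starting material | reagent | free catalyst | impurity | temperature | time | remark |
|---|---|---|---|---|---|---|---|
| north-west | 0.20 M | 0.200 M | 0.20 mM | 40 µM | −20 °C | 12 s |  |
| east | 0.20 M | 0.200 M | 0.20 mM | 40 µM |  | 12 s | at −20 °C until 4.0 s, from then on at 10 °C |
| north-east | 0.20 M | 0.200 M | 0.20 mM | 40 µM | 10 °C | 12 s |  |

* the flask with the highest amount of target, in percent of the starting material charged ("all alike" if they lie within 1.5 percentage points) (north-west / east / north-east / all alike)
* final target, as a percentage of the starting material charged, in north-west
* final target, as a percentage of the starting material charged, in east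
* final target, as a percentage of the starting material charged, in north-east

- the list of constants is for −20 °C, to be carried to other temperatures by the activation energies and enthalpies

Going to 10 °C, I scale the factor 19 of the step with 58.0 kJ mol⁻¹ to the other energies. Binding of starting material and capture by reagent, both at 37.0 kJ mol⁻¹, speed up 6.44-fold, and the binding constant falls to 2.21 M⁻¹. The release constant, for catalyst intermediate C giving free catalyst and target, falls to 2.86 mM.

| | −20 °C | 10 °C |
|---|---|---|
| release constant | 0.24 M | 2.86 mM |
| backward run of catalyst intermediate A | 80.0 s⁻¹ | 3490 s⁻¹ |
| capture by reagent at its charge | 280 s⁻¹ | 1800 s⁻¹ |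
| share of catalyst intermediate A going on | 77.8 % | 34.1 % |

The first row gives the [target] at which catalyst intermediate C and free catalyst stand equal. At −20 °C that value lies above the charge of 0.20 M, so my reckoning does not reach north-west. At 10 °C it lies far below that charge, so for north-east I put the catalyst of the round, 160 µM, the charge less the impurity, into catalyst intermediate C as the resting state. This is product inhibition: [free catalyst] equals the release constant times [catalyst intermediate C] over [target].

The next two rows turn over on warming: the backward run now beats capture, and a third of catalyst intermediate A goes on. The turnover is g times [free catalyst], where g is the binding rate per free catalyst times that share. Multiplying by [target] leaves a right side without [target], so at fixed g the square of [target] grows steadily.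

At the charge, g is 527 s⁻¹, which gives 0.0761 M of target in 12 s. Starting material and reagent fall together, so I take them at the midpoint, 0.162 M, where g is 369 s⁻¹. The square-law time, the charge squared over twice the release constant times the catalyst of the round times g, is then 118 s. The share of the charge turned into target is the square root of the time over this square-law time, so my north-east figure is 31.8 %.

The forecast says 40.5 % for north-west, 28.3 % for east and 29.2 % for north-east, with north-west highest, on the grounds that “product inhibition throttles the warm flasks”. My north-east figure stands above its number.

The run gives 40.7 % in north-west, 28.4 % in east and 29.3 % in north-east, so north-west leads and the forecast holds; a charge of free catalyst of 0.152 mM or 0.256 mM moves the answer for east by 5 points. The main reason in north-east is the backward run of the release: without it, target reaches 84.1 % instead of 29.3 %. The square-law time read from north-east is 140 s, longer than my 118 s. East warms at 4.0 s with 15.6 % target; adding the remaining time over my 118 s to the square of that share gives 30.4 %, and the run reads 28.4 %.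

The numbers are invented; no experiment stands behind them.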